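**Strategy.** Ring A is closed last, through the C1–C10 bond. A primary C1 radical adds 6-exo to C10, the β-carbon of a flat dienoate built from Hagemann's ester; the C9 carboxylate is the acceptor handle and later the anchor for the side chain. The feature exploited is the 1,4-relationship of C18 (on C4, ring A) and the C6 oxygen (ring B): tied as a temporary enol γ-lactone, it lets the tether on the catalytically set C4 centre reach only one face of C10. One event thus fixes C10 (C19/C20 syn, C18 equatorial); C5, C6 and C9 follow by substrate and thermodynamic control.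

Key step: step 5

Remark: labdane numbering is used for all intermediates (C18 = carboxyl carbon on C4, C19 = methyl on C4, C20 = methyl on C10, C17 = exocyclic methylene carbon). Compounds 1, 3, 5, 6 and 7 are racemic or configurationally labile, and the C8/C9 centres of 10–17 and 20–21 are carried as mixtures that converge in steps 12 and 15.

Step 1
Reactants: 1 ethyl 2-methyl-4-oxocyclohex-2-ene-1-carboxylate (Hagemann's ester, racemic); 2 prop-2-en-1-ol (allyl alcohol)
Product: 3 allyl 2-methyl-4-oxocyclohex-2-ene-1-carboxylate (racemic)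
Conditions: Ti(OiPr)4 (5 mol%), allyl alcohol as solvent, 100 °C, EtOH distilled off
Reagents that add atoms: allyl alcohol 2, C=CCO
Why: Titanate-catalysed transesterification swaps the ethyl for an allyl ester, which can be removed at the end under neutral palladium catalysis.

Step 2
Reactants: 3 allyl 2-methyl-4-oxocyclohex-2-ene-1-carboxylate; 4 tert-butyl 2-bromopropanoate (racemic)
Product: 5 allyl 3-(1-tert-butoxy-1-oxopropan-2-yl)-2-methyl-4-oxocyclohex-2-ene-1-carboxylate (mixture of stereoisomers)
Conditions: t-BuOK, t-BuOH–THF, 0 °C to rt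
Reagents that add atoms: tert-butyl 2-bromopropanoate 4, CC(Br)C(=O)OC(C)(C)C
Why: Classical Hagemann's ester alkylation: the extended enolate reacts at ring C3 (labdane C5) by SN2 on the activated α-bromo ester, forming the C4–C5 bond.

Step 3
Reactants: 5 allyl 3-(1-tert-butoxy-1-oxopropan-2-yl)-2-methyl-4-oxocyclohex-2-ene-1-carboxylate
Product: 7 allyl 3,4-dimethyl-2-oxo-2,3,6,7-tetrahydro-1-benzofuran-5-carboxylate (racemic enol lactone), via keto acid 6 (not isolated)
Conditions: TFA, CH2Cl2, rt; concentrate; then Ac2O, NaOAc, 90 °C, under argon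
Reagents that add atoms: none
Why: Acidolysis of the tert-butyl ester followed by enol lactonisation of the γ-keto acid through the conjugated Hagemann dienol should give the C5=C6/C9=C10 dienoate lactone, whose C3–H is acidic because deprotonation gives an aromatic 2-furanolate.

Step 4
Reactants: 7 allyl 3,4-dimethyl-2-oxo-2,3,6,7-tetrahydro-1-benzofuran-5-carboxylate; 8 1,3-diiodopropane
Product: 9 allyl (3S)-3-(3-iodopropyl)-3,4-dimethyl-2-oxo-2,3,6,7-tetrahydro-1-benzofuran-5-carboxylate
Conditions: 1,3-diiodopropane (3 equiv), Cs2CO3 (solid), O-allyl-N-(9-anthracenylmethyl)cinchoninium or -cinchonidinium bromide (10 mol%; the pseudoenantiomer used is the one that delivers the 3S lactone), toluene, −20 °C, under argon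
Reagents that add atoms: 1,3-diiodopropane 8, ICCCI
Why: Asymmetric phase-transfer C-alkylation of the benzofuranone-type enolate, in which the chiral ammonium ion pair shields one enolate face, sets the quaternary C4 centre, the only stereocentre introduced by a chiral reagent.

Step 5
Reactants: 9 allyl (3S)-3-(3-iodopropyl)-3,4-dimethyl-2-oxo-2,3,6,7-tetrahydro-1-benzofuran-5-carboxylate
Product: 10 allyl (2aS,5aS)-2a,5a-dimethyl-2-oxo-2a,3,4,5,5a,6,7,8-octahydro-2H-naphtho[1,8-bc]furan-6-carboxylate (tricyclic enol lactone; C9 epimers)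
Conditions: Bu3SnH (1.3 equiv) and AIBN (0.2 equiv) added by syringe pump over 8 h, benzene (0.005 M), 80 °C
Reagents that add atoms: none
Why: The tributyltin radical abstracts iodine to give the primary C1 radical, which adds to C10, the electrophilic β-carbon of the C9=C10 enoate, and the tertiary α-ester radical at C9 is then reduced by Bu3SnH; the closest known reaction type is the intramolecular Giese radical conjugate addition. Ring A closes in the 6-exo-trig mode through a chair-like transition state, helped by the C3–C4–C5–C10 dihedral angle being already near 60° because C4 lies in the planar enol lactone. The new centre C10 is controlled by C4: the tether leaves the lactone plane on one side only, so C1 bonds to that face and C20 is pushed to the face of C19, with C18 held in the ring plane as the future equatorial ester. C9 forms as a mixture and is reset in step 15. The step needs regioselectivity for C10 over 5-exo attack at C5 or attack at C6, which should be secured by polarity matching (nucleophilic alkyl radical with the electron-poor β-carbon, against electron-rich enol-ester carbons) and by the strain of the alternative bicycles. High dilution and slow stannane addition should suppress simple reduction of the C1 radical.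

Step 6
Reactants: 10 tricyclic enol lactone
Product: 11 5-allyl 1-methyl 1,4a-dimethyl-8-oxodecahydronaphthalene-1,5-dicarboxylate (trans-decalin; C6 ketone, C18 methyl ester, 5-H anti to C20, C19 syn to C20; C9 epimers)
Conditions: MeOH, Et3N, DMAP (cat.), 0 °C to rt
Reagents that add atoms: methanol, CO
Why: Amine-catalysed methanolysis of the strained enol lactone (an activated ester) releases the C18 methyl ester of the target, and the C6 enol should ketonise by protonation of C5 from the face opposite the axial C19 and C20 methyl groups, giving the trans ring fusion.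

Step 7
Reactants: 11 keto diester
Product: 12 5-allyl 1-methyl 1,4a-dimethyl-8-oxo-1,2,3,4,4a,5,8,8a-octahydronaphthalene-1,5-dicarboxylate (C7=C8 enone)
Conditions: IBX (2 equiv), DMSO–toluene, 70 °C
Reagents that add atoms: none
Why: IBX dehydrogenation (Nicolaou) of the ketone can only desaturate C7–C8, because C5 has no β-hydrogen (C4 and C10 are quaternary).

Step 8
Reactants: 12 enone
Product: 13 5-allyl 1-methyl 1,4a-dimethyl-8-oxo-6-(4,4,5,5-tetramethyl-1,3,2-dioxaborolan-2-yl)decahydronaphthalene-1,5-dicarboxylate (C8 boronate)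
Conditions: B2pin2 (1.05 equiv), CuCl (5 mol%), NaOt-Bu (10 mol%), DPEphos (5 mol%), MeOH (2 equiv), THF, rt
Reagents that add atoms: bis(pinacolato)diboron, CC1(C)OB(OC1(C)C)B1OC(C)(C)C(C)(C)O1
Why: Copper-catalysed conjugate borylation places a masked hydroxyl on C8, whose configuration is irrelevant because it becomes a carbonyl.

Step 9
Reactants: 13 β-boryl ketone
Product: 14 5-allyl 1-methyl 8-hydroxy-1,4a-dimethyl-6-(4,4,5,5-tetramethyl-1,3,2-dioxaborolan-2-yl)decahydronaphthalene-1,5-dicarboxylate (equatorial C6 alcohol)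
Conditions: SmI2 (3 equiv), THF–MeOH, −78 °C to rt
Reagents that add atoms: none
Why: Single-electron reduction through the samarium ketyl (dissolving-metal type) should give the thermodynamically preferred equatorial C6 alcohol, with oxygen anti to the axial C19 and C20 methyl groups, whereas hydride would attack that open face and give the axial epimer.

Step 10
Reactants: 14 hydroxy boronate
Product: 15 5-allyl 1-methyl 8-acetoxy-1,4a-dimethyl-6-(4,4,5,5-tetramethyl-1,3,2-dioxaborolan-2-yl)decahydronaphthalene-1,5-dicarboxylate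
Conditions: Ac2O, pyridine, DMAP, rt to 40 °C
Reagents that add atoms: acetic anhydride, CC(=O)OC(C)=O
Why: DMAP-catalysed acetylation of the hindered secondary alcohol installs the C6 acetate of the target.

Step 11
Reactants: 15 acetoxy boronate
Product: 16 5-allyl 1-methyl 8-acetoxy-6-hydroxy-1,4a-dimethyldecahydronaphthalene-1,5-dicarboxylate
Conditions: NaBO3·4H2O, THF–H2O, rt
Reagents that add atoms: sodium perborate, [Na+].OO[B-](O)(O)O
Why: Perborate oxidation of the C–B bond gives the C8 alcohol under conditions mild enough to keep the acetate.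

Step 12
Reactants: 16 C8 alcohol
Product: 17 5-allyl 1-methyl 8-acetoxy-1,4a-dimethyl-6-oxodecahydronaphthalene-1,5-dicarboxylate (β-keto ester; C8 ketone, C9 allyl ester)
Conditions: Dess–Martin periodinane, NaHCO3, CH2Cl2, rt
Reagents that add atoms: none
Why: Dess–Martin oxidation gives the C8/C9 β-keto ester, the classical platform for C9 alkylation in labdane synthesis.

Step 13
Reactants: 18 3-methylpenta-1,4-dien-3-ol
Product: 19 (3E)-5-bromo-3-methylpenta-1,3-diene
Conditions: PBr3 (0.4 equiv), Et2O, −10 °C; used fresh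
Reagents that add atoms: phosphorus tribromide, BrP(Br)Br
Why: Bromination with allylic transposition (SN2′) of the tertiary bis-allylic alcohol should give mainly the conjugated E dienyl bromide.

Step 14
Reactants: 17 β-keto ester; 19 (3E)-5-bromo-3-methylpenta-1,3-diene
Product: 20 5-allyl 1-methyl 8-acetoxy-1,4a-dimethyl-5-[(2E)-3-methylpenta-2,4-dien-1-yl]-6-oxodecahydronaphthalene-1,5-dicarboxylate
Conditions: K2CO3, acetone, rt
Reagents that add atoms: (3E)-5-bromo-3-methylpenta-1,3-diene 19, BrC/C=C(C)/C=C
Why: C-alkylation of the β-keto ester enolate occurs regiospecifically at C9, and because the C7 side is never enolised the β-acetoxy group should not be eliminated.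

Step 15
Reactants: 20 alkylated β-keto ester
Product: 22 methyl 8-acetoxy-1,4a-dimethyl-5-[(2E)-3-methylpenta-2,4-dien-1-yl]-6-oxodecahydronaphthalene-1-carboxylate (C8 ketone, side chain equatorial at C9), via β-keto acid 21 (not isolated)
Conditions: Pd(PPh3)4 (5 mol%), morpholine (3 equiv), THF, 0 °C to rt
Reagents that add atoms: none
Why: Tsuji deallylation through π-allylpalladium and decarboxylation give the C8–C9 enol, which should be protonated axially from the face anti to C20, so the side chain ends equatorial (also the thermodynamic epimer α to the ketone).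

Step 16
Reactants: 22 C8 ketone
Product: 23 methyl (1S,4aS,5R,8R,8aS)-8-acetoxy-1,4a-dimethyl-6-methylidene-5-[(2E)-3-methylpenta-2,4-dien-1-yl]decahydronaphthalene-1-carboxylate (target)
Conditions: Zn, CH2Br2, TiCl4, THF–CH2Cl2, 0 °C to rt
Reagents that add atoms: dibromomethane, BrCBr
Why: Takai–Lombardo methylenation is non-basic and selective for the ketone over the esters, so it should form the exocyclic C8=C17 alkene without β-elimination of the acetate or epimerisation at C9.

**Compound list**

1 | ethyl 2-methyl-4-oxocyclohex-2-ene-1-carboxylate (Hagemann's ester, racemic) | CCOC(=O)C1CCC(=O)C=C1C | starting material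
2 | prop-2-en-1-ol (allyl alcohol) | C=CCO | starting material
3 | allyl 2-methyl-4-oxocyclohex-2-ene-1-carboxylate (racemic) | C=CCOC(=O)C1CCC(=O)C=C1C | intermediate
4 | tert-butyl 2-bromopropanoate (racemic) | CC(Br)C(=O)OC(C)(C)C | starting material
5 | allyl 3-(1-tert-butoxy-1-oxopropan-2-yl)-2-methyl-4-oxocyclohex-2-ene-1-carboxylate (stereoisomer mixture) | C=CCOC(=O)C1CCC(=O)C(C(C)C(=O)OC(C)(C)C)=C1C | intermediate
6 | 2-[3-(allyloxycarbonyl)-2-methyl-6-oxocyclohex-1-en-1-yl]propanoic acid (not isolated) | C=CCOC(=O)C1CCC(=O)C(C(C)C(O)=O)=C1C | intermediate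
7 | allyl 3,4-dimethyl-2-oxo-2,3,6,7-tetrahydro-1-benzofuran-5-carboxylate (racemic) | C=CCOC(=O)C1=C(C)C2=C(CC1)OC(=O)C2C | intermediate
8 | 1,3-diiodopropane | ICCCI | starting material
9 | allyl (3S)-3-(3-iodopropyl)-3,4-dimethyl-2-oxo-2,3,6,7-tetrahydro-1-benzofuran-5-carboxylate | ICCC[C@]1(C)C(=O)OC2=C1C(C)=C(C(=O)OCC=C)CC2 | intermediate
10 | allyl (2aS,5aS)-2a,5a-dimethyl-2-oxo-2a,3,4,5,5a,6,7,8-octahydro-2H-naphtho[1,8-bc]furan-6-carboxylate (C9 epimers) | C=CCOC(=O)C1CCC2=C3[C@@]1(C)CCC[C@]3(C)C(=O)O2 | intermediate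
11 | 5-allyl 1-methyl 1,4a-dimethyl-8-oxodecahydronaphthalene-1,5-dicarboxylate (trans-decalin, C19 syn to C20, 5-H anti to C20; C9 epimers) | C=CCOC(=O)C1CCC(=O)[C@H]2[C@@]1(C)CCC[C@]2(C)C(=O)OC | intermediate
12 | 5-allyl 1-methyl 1,4a-dimethyl-8-oxo-1,2,3,4,4a,5,8,8a-octahydronaphthalene-1,5-dicarboxylate (C7=C8 enone) | C=CCOC(=O)C1C=CC(=O)[C@H]2[C@@]1(C)CCC[C@]2(C)C(=O)OC | intermediate
13 | 5-allyl 1-methyl 1,4a-dimethyl-8-oxo-6-(4,4,5,5-tetramethyl-1,3,2-dioxaborolan-2-yl)decahydronaphthalene-1,5-dicarboxylate (C8/C9 mixture) | C=CCOC(=O)C1C(B3OC(C)(C)C(C)(C)O3)CC(=O)[C@H]2[C@@]1(C)CCC[C@]2(C)C(=O)OC | intermediate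
14 | 5-allyl 1-methyl 8-hydroxy-1,4a-dimethyl-6-(4,4,5,5-tetramethyl-1,3,2-dioxaborolan-2-yl)decahydronaphthalene-1,5-dicarboxylate (equatorial C6–OH) | C=CCOC(=O)C1C(B3OC(C)(C)C(C)(C)O3)C[C@@H](O)[C@H]2[C@@]1(C)CCC[C@]2(C)C(=O)OC | intermediate
15 | 5-allyl 1-methyl 8-acetoxy-1,4a-dimethyl-6-(4,4,5,5-tetramethyl-1,3,2-dioxaborolan-2-yl)decahydronaphthalene-1,5-dicarboxylate | C=CCOC(=O)C1C(B3OC(C)(C)C(C)(C)O3)C[C@@H](OC(C)=O)[C@H]2[C@@]1(C)CCC[C@]2(C)C(=O)OC | intermediate
16 | 5-allyl 1-methyl 8-acetoxy-6-hydroxy-1,4a-dimethyldecahydronaphthalene-1,5-dicarboxylate | C=CCOC(=O)C1C(O)C[C@@H](OC(C)=O)[C@H]2[C@@]1(C)CCC[C@]2(C)C(=O)OC | intermediate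
17 | 5-allyl 1-methyl 8-acetoxy-1,4a-dimethyl-6-oxodecahydronaphthalene-1,5-dicarboxylate (β-keto ester) | C=CCOC(=O)C1C(=O)C[C@@H](OC(C)=O)[C@H]2[C@@]1(C)CCC[C@]2(C)C(=O)OC | intermediate
18 | 3-methylpenta-1,4-dien-3-ol | C=CC(C)(O)C=C | starting material
19 | (3E)-5-bromo-3-methylpenta-1,3-diene | BrC/C=C(C)/C=C | intermediate
20 | 5-allyl 1-methyl 8-acetoxy-1,4a-dimethyl-5-[(2E)-3-methylpenta-2,4-dien-1-yl]-6-oxodecahydronaphthalene-1,5-dicarboxylate (C9 quaternary, mixture) | C=CCOC(=O)C1(C/C=C(C)/C=C)C(=O)C[C@@H](OC(C)=O)[C@H]2[C@@]1(C)CCC[C@]2(C)C(=O)OC | intermediate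
21 | 8-acetoxy-1-(methoxycarbonyl)-1,4a-dimethyl-5-[(2E)-3-methylpenta-2,4-dien-1-yl]-6-oxodecahydronaphthalene-5-carboxylic acid (not isolated) | OC(=O)C1(C/C=C(C)/C=C)C(=O)C[C@@H](OC(C)=O)[C@H]2[C@@]1(C)CCC[C@]2(C)C(=O)OC | intermediate
22 | methyl 8-acetoxy-1,4a-dimethyl-5-[(2E)-3-methylpenta-2,4-dien-1-yl]-6-oxodecahydronaphthalene-1-carboxylate (configuration as in the target) | C=C/C(C)=C/C[C@@H]1C(=O)C[C@@H](OC(C)=O)[C@H]2[C@@]1(C)CCC[C@]2(C)C(=O)OC | intermediate
23 | methyl (1S,4aS,5R,8R,8aS)-8-acetoxy-1,4a-dimethyl-6-methylidene-5-[(2E)-3-methylpenta-2,4-dien-1-yl]decahydronaphthalene-1-carboxylate | C=C/C(C)=C/C[C@@H]1C(=C)C[C@@H](OC(C)=O)[C@H]2[C@@]1(C)CCC[C@]2(C)C(=O)OC | target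

Total step count: 16. Longest linear sequence: 15 steps (steps 1–12 and 14–16; step 13 prepares the side-chain bromide).

**Steps most likely to fail**

Step 5. The C1 radical may be reduced by the stannane before it cyclises, or it may close at the wrong alkene carbon (5-exo at C5) because addition to the fully substituted C10 is slow. The fallback replaces the radical by a polar ring closure. From 9, displacement of iodide with NaNO2 in DMF would give the nitroalkane allyl (3S)-3,4-dimethyl-3-(3-nitropropyl)-2-oxo-2,3,6,7-tetrahydro-1-benzofuran-5-carboxylate F1. DBU in MeCN would then trigger a reversible intramolecular nitronate Michael addition to C10 (6-exo, polar regiocontrol for the electron-poor β-carbon) to give the nitro tricycle allyl (2aS,5aS)-2a,5a-dimethyl-5-nitro-2-oxo-2a,3,4,5,5a,6,7,8-octahydro-2H-naphtho[1,8-bc]furan-6-carboxylate F2. Radical denitration (Bu3SnH, AIBN, toluene, 110 °C) returns to 10.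

Step 4. The ion pair may discriminate the enolate faces poorly (low enantiomeric purity), or the unactivated diiodide may alkylate slowly or at oxygen. The fallback builds the chain by conjugate addition instead of alkylation. From 7, Michael addition to acrolein with a cinchona-derived bifunctional squaramide catalyst (toluene, −20 °C) would give the aldehyde allyl (3S)-3,4-dimethyl-2-oxo-3-(3-oxopropyl)-2,3,6,7-tetrahydro-1-benzofuran-5-carboxylate F3. Reduction with NaBH4 and CeCl3·7H2O (MeOH, −78 °C) would give the alcohol allyl (3S)-3-(3-hydroxypropyl)-3,4-dimethyl-2-oxo-2,3,6,7-tetrahydro-1-benzofuran-5-carboxylate F4, which is converted at once (PPh3, I2, imidazole, CH2Cl2, 0 °C) into 9 before it can translactonise.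

Step 9. Hydrogen may be delivered from the open face to give the axial alcohol, or the allyl ester may be cleaved reductively. The fallback separates reduction from stereocontrol. From 13, NaBH4 (MeOH, −20 °C) would give the axial C6 epimer 5-allyl 1-methyl 8-epi-8-hydroxy-1,4a-dimethyl-6-(4,4,5,5-tetramethyl-1,3,2-dioxaborolan-2-yl)decahydronaphthalene-1,5-dicarboxylate F5. Reversible transfer dehydrogenation with Ru(CO)2Cl(η5-C5Ph5) and t-BuOK (toluene, rt to 50 °C) would then equilibrate it to the equatorial alcohol 14.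

**Further compounds**

F1 | step 5 | allyl (3S)-3,4-dimethyl-3-(3-nitropropyl)-2-oxo-2,3,6,7-tetrahydro-1-benzofuran-5-carboxylate | [O-][N+](=O)CCC[C@]1(C)C(=O)OC2=C1C(C)=C(C(=O)OCC=C)CC2
F2 | step 5 | allyl (2aS,5aS)-2a,5a-dimethyl-5-nitro-2-oxo-2a,3,4,5,5a,6,7,8-octahydro-2H-naphtho[1,8-bc]furan-6-carboxylate (C1/C9 mixture) | C=CCOC(=O)C1CCC2=C3[C@@]1(C)C([N+](=O)[O-])CC[C@]3(C)C(=O)O2
F3 | step 4 | allyl (3S)-3,4-dimethyl-2-oxo-3-(3-oxopropyl)-2,3,6,7-tetrahydro-1-benzofuran-5-carboxylate | O=CCC[C@]1(C)C(=O)OC2=C1C(C)=C(C(=O)OCC=C)CC2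
F4 | step 4 | allyl (3S)-3-(3-hydroxypropyl)-3,4-dimethyl-2-oxo-2,3,6,7-tetrahydro-1-benzofuran-5-carboxylate | OCCC[C@]1(C)C(=O)OC2=C1C(C)=C(C(=O)OCC=C)CC2
F5 | step 9 | 5-allyl 1-methyl 8-epi-8-hydroxy-1,4a-dimethyl-6-(4,4,5,5-tetramethyl-1,3,2-dioxaborolan-2-yl)decahydronaphthalene-1,5-dicarboxylate (axial C6–OH) | C=CCOC(=O)C1C(B3OC(C)(C)C(C)(C)O3)C[C@H](O)[C@H]2[C@@]1(C)CCC[C@]2(C)C(=O)OC
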